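Ring A is the 2-hydroxy-4-methoxy-6-methylbenzoyl unit (primed locants) and ring B the 2-hydroxy-6-pentylbenzoic acid unit. The retrosynthesis first removes a benzyl group from the CO2H and cuts the 4'-O–CH3 bond.
The central cut breaks two bonds at once, the depside bond C(=O)–O(C4) and the ring A bond C1'–C6'. This unfolds ring A into a 3,5,7-trioxooctanoyl chain, delivered as an acylketene from a diketo-dioxinone.
Enabling feature: in both rings the carboxyl carbon, the oxygenated C2 and C4 and the alkyl-bearing C6 stand in the 1,3,5,7 pattern of a tetraketide. Each benzene is therefore a folded 3,5,7-triketo ester whose ester oxygen can come from any O–H trap, here the unchelated 4-OH of ring B.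
Ring B is opened the same way (C1–C6 and the benzyl ester C–O bond). Both chains go back to one keto-dioxinone, extended at its terminal CH3 by a hexanoyl or an acetyl unit.
Forward order: common keto-dioxinone, two chain extensions, ring B closed on benzyl alcohol, ring A closed on O-4 of ring B as the halves are joined, 4'-O-methylation, hydrogenolysis.
Stereochemistry: the target is achiral. The only sp3 centres on the way belong to two transient aldol carbinols and disappear on aromatisation.

Key step: step 6

Remark: LiN(SiMe3)2 and LiN(iPr)2 are taken as commercial solutions, and open-chain locants count from the ester or ketene carbon as C1.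

Step 1
Reactants: 1 dioxinone [2,2,6-trimethyl-4H-1,3-dioxin-4-one]; 2 acetyl chloride
Product: 3 keto-dioxinone [2,2-dimethyl-6-(2-oxopropyl)-4H-1,3-dioxin-4-one]
Conditions: 1 (2 equiv), LiN(SiMe3)2 (2 equiv), THF, −78 °C; 2 (1 equiv), −78 °C; 1 M HCl
Reagents that add atoms: none
Why: LiN(SiMe3)2 removes a proton from the 6-methyl group and the extended dienolate is acylated at that γ-carbon by the acid chloride (vinylogous Claisen-type C-acylation), the second equivalent of dienolate taking up the more acidic proton of 3 so that a second acylation is suppressed.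

Step 2
Reactants: 4 hexanoyl chloride
Product: 5 N-methoxy-N-methylhexanamide
Conditions: MeNH(OMe)·HCl, K2CO3, CH2Cl2/H2O, 0 °C → rt
Reagents that add atoms: N,O-dimethylhydroxylamine hydrochloride, CNOC.Cl
Why: Schotten–Baumann N-acylation by an unhindered acid chloride is much faster than its hydrolysis in the two-phase medium and gives the amide type that later stops acyl transfer at the ketone stage.

Step 3
Reactants: 3 keto-dioxinone; 5 N-methoxy-N-methylhexanamide
Product: 6 pentyl diketo-dioxinone [6-(2,4-dioxononyl)-2,2-dimethyl-4H-1,3-dioxin-4-one]
Conditions: 3 (1.5 equiv), LiN(iPr)2 (3.1 equiv), THF, −78 → −40 °C; 5 (1 equiv), −78 → −20 °C; 1 M HCl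
Reagents that add atoms: none
Why: Two deprotonations of 3 (first the CH2 flanked by ketone and dioxinone, then the terminal CH3) leave the terminal carbon as the most reactive site, and its Claisen-type acylation by an N-methoxy-N-methyl amide rests at the chelated tetrahedral stage until the acid quench, so the acidic 1,3-diketone is never released in front of unreacted nucleophile.

Step 4
Reactants: 6 pentyl diketo-dioxinone; 7 benzyl alcohol
Product: 11 benzyl 2,4-dihydroxy-6-pentylbenzoate, via acylketene 8 (not isolated), via benzyl 3,5,7-trioxododecanoate 9 (not isolated), via aldol carbinol 10 (not isolated)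
Conditions: 7 (1.2 equiv), PhMe, 110 °C; cool, CH2Cl2, Et3N, rt; TFA, rt
Reagents that add atoms: none
Why: Retro-hetero-Diels–Alder loss of acetone, capture of the acylketene by a primary alcohol, amine-promoted C2-to-C7 aldol closure and acid dehydration make up the established resorcylate benzannulation of diketo-dioxinones, and the benzyl ester it installs can later be removed without touching an aryl ester.

Step 5
Reactants: 3 keto-dioxinone; 12 N-methoxy-N-methylacetamide
Product: 13 methyl diketo-dioxinone [6-(2,4-dioxopentyl)-2,2-dimethyl-4H-1,3-dioxin-4-one]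
Conditions: 3 (1.5 equiv), LiN(iPr)2 (3.1 equiv), THF, −78 → −40 °C; 12 (1 equiv), −78 → −20 °C; 1 M HCl
Reagents that add atoms: none
Why: The same terminal-carbon Claisen-type acylation of doubly deprotonated 3 applies, and adding the small unhindered amide at −78 °C to an excess of the nucleophile lets addition to the carbonyl group compete successfully against proton abstraction from its acetyl group.

Step 6
Reactants: 11 benzyl 2,4-dihydroxy-6-pentylbenzoate; 13 methyl diketo-dioxinone
Product: 17 benzyl 4-(2,4-dihydroxy-6-methylbenzoyloxy)-2-hydroxy-6-pentylbenzoate, via acylketene 14 (not isolated), via aryl 3,5,7-trioxooctanoate 15 (not isolated), via aldol carbinol 16 (not isolated)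
Conditions: 11 (1.3 equiv, ca. 0.5 M in PhMe), 110 °C, slow addition of 13; cool to 0 °C, CH2Cl2, Et3N, 0 °C → rt; TFA, rt
Reagents that add atoms: none
Why: Heating 13 triggers a retro-hetero-Diels–Alder loss of acetone, and the ketene carbon of 14 is attacked by the free 4-OH of 11, which creates the C(=O)–O(C4) depside bond in 15. Et3N then enolises the C2 methylene between the ester and the C3 ketone, C2 adds to the C7 ketone to give carbinol 16, and TFA removes water so that the C3 and C5 ketones tautomerise to the 2'- and 4'-phenols of ring A in 17. The closest known reaction type is the resorcylate benzannulation of diketo-dioxinones (thermolysis, O–H capture of the acylketene, aldol aromatisation), taken together with the acetoacetylation of phenols by dioxinone-derived acylketenes. The single ring closed is the six-membered carbocycle C2–C7, by 6-exo-trig attack on the C7 carbonyl (enolendo if the nucleophile is drawn as the C2=C3 enolate, enolexo if drawn as the ester enolate, both favourable at this ring size). The two sp3 centres of 16 form without control and are erased by aromatisation, so no stereocentre has to be governed. Two selectivities are needed: acylation at the 4-OH, secured because the 2-OH of 11 is tied by a hydrogen bond to the benzyl ester carbonyl and crowded by it, and aldol closure in preference to lactonisation through the C5 enol oxygen or C6-to-C1 Claisen closure (both would expel the phenol), secured by a high phenol concentration during thermolysis and a weak amine base in an alcohol-free medium at or below room temperature.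

Step 7
Reactants: 17 benzyl 4-(2,4-dihydroxy-6-methylbenzoyloxy)-2-hydroxy-6-pentylbenzoate
Product: 18 benzyl 2-hydroxy-4-(2-hydroxy-4-methoxy-6-methylbenzoyloxy)-6-pentylbenzoate
Conditions: MeOH (1.1 equiv), PPh3 (1.1 equiv), DIAD (1.1 equiv), THF, 0 °C → rt
Reagents that add atoms: methanol, CO
Why: Mitsunobu O-alkylation needs a phenol that is acidic and free enough to protonate the betaine, which singles out the 4'-OH (para to the ester carbonyl, no hydrogen bond) over the two ortho-hydroxyls locked to their carbonyl groups, and the neutral medium spares the aryl ester.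

Step 8
Reactants: 18 benzyl 2-hydroxy-4-(2-hydroxy-4-methoxy-6-methylbenzoyloxy)-6-pentylbenzoate
Product: 19 2-hydroxy-4-(2-hydroxy-4-methoxy-6-methylbenzoyloxy)-6-pentylbenzoic acid (target)
Conditions: H2 (1 atm), 10% Pd/C, EtOAc, rt
Reagents that add atoms: none
Why: Catalytic hydrogenolysis cleaves only the benzylic C–O bond and leaves the aryl ester, the methyl ether and the phenols alone, while the neutral room-temperature medium avoids decarboxylation of the electron-rich salicylic acid.

Compound list
1 | 2,2,6-trimethyl-4H-1,3-dioxin-4-one | CC1=CC(=O)OC(C)(C)O1 | starting material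
2 | acetyl chloride | CC(=O)Cl | starting material
3 | 2,2-dimethyl-6-(2-oxopropyl)-4H-1,3-dioxin-4-one | CC(=O)CC1=CC(=O)OC(C)(C)O1 | intermediate
4 | hexanoyl chloride | CCCCCC(=O)Cl | starting material
5 | N-methoxy-N-methylhexanamide | CCCCCC(=O)N(C)OC | intermediate
6 | 6-(2,4-dioxononyl)-2,2-dimethyl-4H-1,3-dioxin-4-one | CCCCCC(=O)CC(=O)CC1=CC(=O)OC(C)(C)O1 | intermediate
7 | benzyl alcohol | OCc1ccccc1 | starting material
8 | 3,5,7-trioxododec-1-en-1-one (acylketene, not isolated) | CCCCCC(=O)CC(=O)CC(=O)C=C=O | intermediate
9 | benzyl 3,5,7-trioxododecanoate (not isolated) | CCCCCC(=O)CC(=O)CC(=O)CC(=O)OCc1ccccc1 | intermediate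
10 | benzyl 2-hydroxy-4,6-dioxo-2-pentylcyclohexane-1-carboxylate (not isolated, mixture of stereoisomers, centres erased in the same step) | CCCCCC1(O)CC(=O)CC(=O)C1C(=O)OCc1ccccc1 | intermediate
11 | benzyl 2,4-dihydroxy-6-pentylbenzoate | CCCCCc1cc(O)cc(O)c1C(=O)OCc1ccccc1 | intermediate
12 | N-methoxy-N-methylacetamide | CC(=O)N(C)OC | starting material
13 | 6-(2,4-dioxopentyl)-2,2-dimethyl-4H-1,3-dioxin-4-one | CC(=O)CC(=O)CC1=CC(=O)OC(C)(C)O1 | intermediate
14 | 3,5,7-trioxooct-1-en-1-one (acylketene, not isolated) | CC(=O)CC(=O)CC(=O)C=C=O | intermediate
15 | benzyl 2-hydroxy-6-pentyl-4-(3,5,7-trioxooctanoyloxy)benzoate (not isolated) | CCCCCc1cc(OC(=O)CC(=O)CC(=O)CC(C)=O)cc(O)c1C(=O)OCc1ccccc1 | intermediate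
16 | benzyl 2-hydroxy-4-(2-hydroxy-2-methyl-4,6-dioxocyclohexane-1-carbonyloxy)-6-pentylbenzoate (not isolated, mixture of stereoisomers, centres erased in the same step) | CCCCCc1cc(OC(=O)C2C(=O)CC(=O)CC2(C)O)cc(O)c1C(=O)OCc1ccccc1 | intermediate
17 | benzyl 4-(2,4-dihydroxy-6-methylbenzoyloxy)-2-hydroxy-6-pentylbenzoate | CCCCCc1cc(OC(=O)c2c(C)cc(O)cc2O)cc(O)c1C(=O)OCc1ccccc1 | intermediate
18 | benzyl 2-hydroxy-4-(2-hydroxy-4-methoxy-6-methylbenzoyloxy)-6-pentylbenzoate | CCCCCc1cc(OC(=O)c2c(C)cc(OC)cc2O)cc(O)c1C(=O)OCc1ccccc1 | intermediate
19 | 2-hydroxy-4-(2-hydroxy-4-methoxy-6-methylbenzoyloxy)-6-pentylbenzoic acid | CCCCCc1cc(OC(=O)c2c(C)cc(OC)cc2O)cc(O)c1C(=O)O | target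

Total step count: 8. Longest linear sequence: 6 steps (steps 1, 3, 4, 6, 7, 8).

Steps most likely to fail

Step 6. Capture of the ketene by a weakly nucleophilic phenol may be outrun by intramolecular O-acylation through the C5 enol. The activated aryl ester may also be lost again by expulsion of the phenol during the base treatment. The fallback sets out from 13 and 11 and closes ring A before the ester is made.
- Et3N in CH2Cl2 should aromatise 13 directly, with the acetonide retained, to 7-hydroxy-2,2,5-trimethyl-4H-1,3-benzodioxin-4-one F1.
- MeI and K2CO3 in acetone should convert its only phenol into 7-methoxy-2,2,5-trimethyl-4H-1,3-benzodioxin-4-one F2.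
- KOH in DMSO/H2O at 80 °C followed by cold acidification should open the acetonide to 2-hydroxy-4-methoxy-6-methylbenzoic acid F3.
- Condensation of this acid with 11 by trifluoroacetic anhydride in toluene at room temperature (mixed-anhydride depside esterification, again at the unchelated 4-OH) comes back to the route at 18, so step 7 is skipped.

Step 5. Proton transfer from the acetyl group of the amide to the strongly basic, doubly deprotonated 3 may return both partners unchanged, and acyl transfer may be sluggish at low temperature. The fallback sets out from 3 and replaces acylation by aldol addition and oxidation.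
- The same doubly deprotonated 3, made with LiN(iPr)2 in THF at −78 °C, is given acetaldehyde, a far faster electrophile. This should give racemic 6-(4-hydroxy-2-oxopentyl)-2,2-dimethyl-4H-1,3-dioxin-4-one F4.
- Dess–Martin oxidation in CH2Cl2 removes the carbinol centre and comes back to the route at 13.

Step 7. Discrimination between the free phenol and the two hydrogen-bonded phenols may be incomplete, that is, over-alkylation on a late and precious intermediate. The fallback sets out from 17 and moves the selectivity from the alkylation to a dealkylation.
- Excess MeI and K2CO3 in refluxing acetone should drive all three phenols to benzyl 4-(2,4-dimethoxy-6-methylbenzoyloxy)-2-methoxy-6-pentylbenzoate F5.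
- BCl3 in CH2Cl2 (−78 → 0 °C) then cleaves, by chelation to the neighbouring carbonyl oxygens, only the two methyl ethers ortho to an ester and leaves the 4'-methoxy group. This comes back to the route at 18.
- Any material that also loses its benzyl group at this point is already 19 and passes unchanged through step 8.

Further compounds
F1 | step 6 | 7-hydroxy-2,2,5-trimethyl-4H-1,3-benzodioxin-4-one | Cc1cc(O)cc2OC(C)(C)OC(=O)c12
F2 | step 6 | 7-methoxy-2,2,5-trimethyl-4H-1,3-benzodioxin-4-one | COc1cc(C)c2C(=O)OC(C)(C)Oc2c1
F3 | step 6 | 2-hydroxy-4-methoxy-6-methylbenzoic acid | COc1cc(C)c(C(=O)O)c(O)c1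
F4 | step 5 | 6-(4-hydroxy-2-oxopentyl)-2,2-dimethyl-4H-1,3-dioxin-4-one (racemic) | CC(O)CC(=O)CC1=CC(=O)OC(C)(C)O1
F5 | step 7 | benzyl 4-(2,4-dimethoxy-6-methylbenzoyloxy)-2-methoxy-6-pentylbenzoate | CCCCCc1cc(OC(=O)c2c(C)cc(OC)cc2OC)cc(OC)c1C(=O)OCc1ccccc1
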